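**Retrosynthetic overview**
- The last step is global O-demethylation of the tri-O-methyl ether of the target; both benzene rings are bought, so the 21-membered macrocycle is the only ring made.
- The macrocycle is closed by ring-closing metathesis between a ring B styrene and a ring A tetradec-13-enyl terminus, and the alkene is then hydrogenated to the (CH2)14 bridge.
- The styrene comes from Wittig methylenation of an aryl aldehyde; the diaryl ether before it comes from Ullmann coupling of a ring A phenol with a ring B aryl bromide.
- The ring A phenol comes from B-alkyl Suzuki coupling of 3-bromo-5-methoxyphenol with the mono-9-BBN adduct of tetradeca-1,13-diene; the ring B bromide comes from O-methylation of 3-bromo-2-hydroxy-5-methoxybenzaldehyde.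

Assumption: the SMILES has no stereodescriptors and the molecule has no stereogenic element (the 21-membered ring is too loose for stable planar chirality), so the "single enantiomer" is the achiral compound itself.

**Route**

Step 1
Reactants: 1 tetradeca-1,13-diene; 2 3-bromo-5-methoxyphenol
Product: 4 3-methoxy-5-(tetradec-13-en-1-yl)phenol, via tetradec-13-enyl-9-BBN 3 (not isolated)
Conditions: 1 (4 equiv), 9-BBN (1.3 equiv), THF, 0 °C → rt; then 2 (1.0 equiv), Pd(dppf)Cl2 (5 mol %), 3 M aq K3PO4, DMF, 60 °C
Reagents that add atoms: none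
Why: Anti-Markovnikov hydroboration of one terminal alkene of the excess symmetric diene followed by B-alkyl Suzuki–Miyaura coupling at the aryl bromide forms the aryl–CH2 bond while the second alkene and the free phenol are left alone, and no stereocentre is created.

Step 2
Reactants: 5 3-bromo-2-hydroxy-5-methoxybenzaldehyde
Product: 6 3-bromo-2,5-dimethoxybenzaldehyde
Conditions: MeI, K2CO3, DMF, rt
Reagents that add atoms: iodomethane, CI
Why: Williamson etherification of the acidic salicylaldehyde-type phenol masks it before the copper-mediated coupling, and no stereocentre is involved.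

Step 3
Reactants: 4 3-methoxy-5-(tetradec-13-en-1-yl)phenol; 6 3-bromo-2,5-dimethoxybenzaldehyde
Product: 7 2,5-dimethoxy-3-[3-methoxy-5-(tetradec-13-en-1-yl)phenoxy]benzaldehyde
Conditions: CuI (10 mol %), N,N-dimethylglycine·HCl (30 mol %), Cs2CO3, 1,4-dioxane, 90 °C
Reagents that add atoms: none
Why: Ligand-accelerated Ullmann diaryl ether synthesis joins the phenoxide to the aryl bromide at a temperature that the non-enolisable aldehyde and the terminal alkene tolerate, and no stereocentre is formed.

Step 4
Reactants: 7 2,5-dimethoxy-3-[3-methoxy-5-(tetradec-13-en-1-yl)phenoxy]benzaldehyde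
Product: 8 1-ethenyl-2,5-dimethoxy-3-[3-methoxy-5-(tetradec-13-en-1-yl)phenoxy]benzene
Conditions: Ph3PCH3Br, KOtBu, THF, 0 °C → rt
Reagents that add atoms: methyltriphenylphosphonium bromide, C[P+](c1ccccc1)(c1ccccc1)c1ccccc1.[Br-]
Why: Wittig methylenation of the non-enolisable aryl aldehyde gives the styrene needed as the second metathesis partner, with no stereochemical issue.

Step 5
Reactants: 8 1-ethenyl-2,5-dimethoxy-3-[3-methoxy-5-(tetradec-13-en-1-yl)phenoxy]benzene
Product: 9 21-membered macrocyclic alkene (ring B–CH=CH–(CH2)12–ring A; E major)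
Conditions: second-generation Grubbs catalyst (H2IMes)(PCy3)Cl2Ru=CHPh (5 mol %), CH2Cl2 (1 mM), 40 °C
Reagents that add atoms: none
Why: Ring-closing metathesis at high dilution starts at the unhindered terminal alkene, closes onto the styrene and is driven by loss of ethene; the E/Z ratio does not matter because the alkene is hydrogenated next.

Step 6
Reactants: 9 21-membered macrocyclic alkene
Product: 10 saturated macrocycle (tri-O-methyl ether of the target)
Conditions: H2 (1 atm), 10% Pd/C, EtOAc, rt
Reagents that add atoms: none
Why: Heterogeneous catalytic hydrogenation saturates the disubstituted alkene without cleaving aryl methyl or diaryl ethers, and creates no stereocentre.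

Step 7
Reactants: 10 saturated macrocycle (tri-O-methyl ether of the target)
Product: 12 target triol CNP0393720.0, via tris(dibromoboryl) ether 11 (not isolated)
Conditions: BBr3 (9 equiv), CH2Cl2, −78 °C → rt; then degassed H2O, 0 °C, work-up under argon
Reagents that add atoms: none
Why: Lewis acid mediated SN2 demethylation of the three aryl methyl ethers leaves the diaryl ether intact because neither of its carbons can undergo backside attack, and the achiral target is released on hydrolysis of the aryl borates.

**Compound list**

1 | tetradeca-1,13-diene | C=CCCCCCCCCCCCC=C | starting material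
2 | 3-bromo-5-methoxyphenol | COc1cc(O)cc(Br)c1 | starting material
3 | 9-(tetradec-13-en-1-yl)-9-borabicyclo[3.3.1]nonane | C=CCCCCCCCCCCCCB1C2CCCC1CCC2 | intermediate
4 | 3-methoxy-5-(tetradec-13-en-1-yl)phenol | COc1cc(O)cc(CCCCCCCCCCCCC=C)c1 | intermediate
5 | 3-bromo-2-hydroxy-5-methoxybenzaldehyde | COc1cc(Br)c(O)c(C=O)c1 | starting material
6 | 3-bromo-2,5-dimethoxybenzaldehyde | COc1cc(Br)c(OC)c(C=O)c1 | intermediate
7 | 2,5-dimethoxy-3-[3-methoxy-5-(tetradec-13-en-1-yl)phenoxy]benzaldehyde | COc1cc(Oc2cc(OC)cc(CCCCCCCCCCCCC=C)c2)c(OC)c(C=O)c1 | intermediate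
8 | 1-ethenyl-2,5-dimethoxy-3-[3-methoxy-5-(tetradec-13-en-1-yl)phenoxy]benzene | COc1cc(Oc2cc(OC)cc(CCCCCCCCCCCCC=C)c2)c(OC)c(C=C)c1 | intermediate
9 | 21-membered macrocyclic alkene: ring A (5-methoxy-1,3-phenylene) and ring B (2,5-dimethoxy-1,3-phenylene) joined C1(A)–O–C1(B) and C3(B)–CH=CH–(CH2)12–C3(A); E isomer drawn, minor Z isomer carried along | COc1cc2cc(c1)Oc1cc(OC)cc(c1OC)/C=C/CCCCCCCCCCCC2 | intermediate
10 | saturated macrocycle, tri-O-methyl ether of the target: rings A and B as in 9, joined C1(A)–O–C1(B) and C3(B)–(CH2)14–C3(A) | COc1cc2cc(c1)Oc1cc(OC)cc(c1OC)CCCCCCCCCCCCCC2 | intermediate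
11 | tris(dibromoboryl) ether of the target (the three phenol oxygens each carry BBr2) | BrB(Br)Oc1cc2cc(c1)Oc1cc(OB(Br)Br)cc(c1OB(Br)Br)CCCCCCCCCCCCCC2 | intermediate
12 | target CNP0393720.0: ring A (5-hydroxy-1,3-phenylene) and ring B (2,5-dihydroxy-1,3-phenylene) joined C1(A)–O–C1(B) and C3(B)–(CH2)14–C3(A); achiral | Oc1cc2cc(c1)Oc1cc(O)cc(c1O)CCCCCCCCCCCCCC2 | target

**Totals**

Total step count: 7. Longest linear sequence: 6 steps (1 → 3 → 4 → 5 → 6 → 7; the branch through step 2 is equally long).

**Three steps most likely to fail, with fallbacks**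

Step 5 (macrocyclic ring-closing metathesis) is the riskiest. A 21-membered ring competes with oligomerisation, and the ortho-methoxystyrene can hold the ruthenium carbene as a chelate. The fallback changes the ring-closing bond construction to a carbonyl reductive coupling. It sets out from 7: Lemieux–Johnson cleavage of the terminal alkene (OsO4 cat., NaIO4, 2,6-lutidine, dioxane/H2O) gives the dialdehyde 13-[3-(3-formyl-2,5-dimethoxyphenoxy)-5-methoxyphenyl]tridecanal F1. Intramolecular McMurry coupling of F1 with low-valent titanium (TiCl3(DME)1.5, Zn–Cu couple, DME, reflux, syringe-pump addition) then joins the two formyl carbons and comes back to the route at 9.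

Step 3 (Ullmann coupling) is next. The aryl bromide carries an ortho methoxy group and the phenol is only moderately nucleophilic. The fallback replaces the halide coupling by an oxidative boron-based etherification. It sets out from 6: Miyaura borylation (B2pin2, Pd(dppf)Cl2, KOAc, dioxane, 80 °C) gives 2,5-dimethoxy-3-(4,4,5,5-tetramethyl-1,3,2-dioxaborolan-2-yl)benzaldehyde F2. Chan–Lam–Evans coupling of F2 with phenol 4 (Cu(OAc)2, pyridine, 4 Å molecular sieves, air, CH2Cl2, rt) comes back to the route at 7.

Step 1 (mono-hydroboration and B-alkyl Suzuki coupling) is third. The mono-adduct forms statistically and the electron-rich bromophenoxide adds slowly to zerovalent palladium. The fallback reverses the polarity, with an aryl nucleophile and an alkyl electrophile. It sets out from 2: silylation (TBSCl, imidazole, DMF) gives tert-butyl(3-bromo-5-methoxyphenoxy)dimethylsilane F3. Magnesium insertion (Mg, THF, reflux) gives {3-[tert-butyl(dimethyl)silyloxy]-5-methoxyphenyl}magnesium bromide F4. Kochi coupling with 14-bromotetradec-1-ene (BrCCCCCCCCCCCCC=C; Li2CuCl4 cat., THF, −10 °C → rt) gives tert-butyl[3-methoxy-5-(tetradec-13-en-1-yl)phenoxy]dimethylsilane F5. TBAF in THF removes the silyl group and comes back to the route at 4. I have taken 14-bromotetradec-1-ene to be a catalogue reagent; that is from memory and should be confirmed.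

**Further compounds**

F1 | step 5 | 13-[3-(3-formyl-2,5-dimethoxyphenoxy)-5-methoxyphenyl]tridecanal | COc1cc(Oc2cc(OC)cc(CCCCCCCCCCCCC=O)c2)c(OC)c(C=O)c1
F2 | step 3 | 2,5-dimethoxy-3-(4,4,5,5-tetramethyl-1,3,2-dioxaborolan-2-yl)benzaldehyde | COc1cc(B2OC(C)(C)C(C)(C)O2)c(OC)c(C=O)c1
F3 | step 1 | tert-butyl(3-bromo-5-methoxyphenoxy)dimethylsilane | COc1cc(Br)cc(O[Si](C)(C)C(C)(C)C)c1
F4 | step 1 | {3-[tert-butyl(dimethyl)silyloxy]-5-methoxyphenyl}magnesium bromide | COc1cc([Mg]Br)cc(O[Si](C)(C)C(C)(C)C)c1
F5 | step 1 | tert-butyl[3-methoxy-5-(tetradec-13-en-1-yl)phenoxy]dimethylsilane | COc1cc(O[Si](C)(C)C(C)(C)C)cc(CCCCCCCCCCCCC=C)c1
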